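**Retrosynthetic overview**
- The quinone is unmasked last, from the only para-dimethoxy pair (C3'/C6') of 5-hydroxy-3,7-dimethoxy-2-(2,3,4,6-tetramethoxyphenyl)chromone. Ring B is bought as an arene.
- Rings A and C are cut together. O1–C2 (cyclodehydration) and C4a–C8a (Claisen) lead back to an open, pyrone-masked pentaketide, pyronyl-CH2-CO-CH(OMe)-CO-Ar.
- The C2–C3 cut gives an aroyl chloride and the dianion of a pyronyl methoxymethyl ketone. The C4–C4a cut gives lithiated 4-methoxy-6-methyl-2-pyrone and methyl methoxyacetate.
- The aroyl chloride comes from 1,2,3,5-tetramethoxybenzene by ortho-lithiation and CO2.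
- Ring order: B (purchased), then A and C in one flask. The sacrificed 2-pyrone supplies five ring A carbons and the 5-OH/7-OMe pattern.

Assumption: the SMILES holds no stereocentre, no stereo-defined double bond and no assigned axis, so the target is treated as achiral and needs no enantiocontrol; 1,2,3,5-tetramethoxybenzene is taken as a catalogue chemical.

**Step 1**
Reactants: 1 4-methoxy-6-methyl-2H-pyran-2-one; 2 methyl methoxyacetate
Product: 4 4-methoxy-6-(3-methoxy-2-oxopropyl)-2H-pyran-2-one, via lithiated pyrone 3 (not isolated)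
Conditions: LiN(i-Pr)2 (2.1 equiv), THF, −78 °C, 30 min; 2 (1.1 equiv), −78 → −20 °C; dilute aq. HCl
Reagents that add atoms: none
Why: Crossed Claisen condensation of a vinylogous ester enolate: LiN(i-Pr)2 deprotonates the C6-methyl group, the extended dienolate 3 attacks the unhindered ester through its exocyclic carbon, the second equivalent of base stores the more acidic product as its enolate so it is not acylated twice, and no stereocentre is formed.

**Step 2**
Reactants: 5 1,2,3,5-tetramethoxybenzene
Product: 7 2,3,4,6-tetramethoxybenzoic acid, via aryllithium 6 (not isolated)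
Conditions: n-BuLi (1.1 equiv), THF, 0 °C → rt, 2 h; CO2 (g), −78 °C → rt; dilute aq. HCl
Reagents that add atoms: carbon dioxide, O=C=O
Why: Directed ortho-metalation then carboxylation: the two free ring positions are equivalent and each is flanked by two OMe groups, so one aryllithium forms and CO2 traps it, and no stereocentre is formed.

**Step 3**
Reactants: 4 4-methoxy-6-(3-methoxy-2-oxopropyl)-2H-pyran-2-one (2.0 equiv); 7 2,3,4,6-tetramethoxybenzoic acid
Product: 10 2-methoxy-4-(4-methoxy-2-oxo-2H-pyran-6-yl)-1-(2,3,4,6-tetramethoxyphenyl)butane-1,3-dione, via acid chloride 8 (not isolated), via dilithio dianion 9 (not isolated)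
Conditions: flask a: 7, (COCl)2 (1.2 equiv), DMF (cat.), CH2Cl2, 0 °C → rt, evaporate; flask b: 4, LiN(i-Pr)2 (4.1 equiv), THF, −78 → −30 °C; add 8 in THF at −78 °C, → −20 °C; dilute aq. HCl; surplus 4 recovered
Reagents that add atoms: none
Why: Acid chloride formation followed by C-acylation of a 1,3-dicarbonyl-type dianion (Hauser–Harris dianion chemistry): the carbanion made last, at the CH2OMe carbon, is the most nucleophilic site and takes the aroyl chloride, the second equivalent of 9 acts as base for the acidic product, and the new CH(OMe) centre is racemic, enolisable and erased in step 4.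

**Step 4 (key step: rings A and C)**
Reactants: 10 2-methoxy-4-(4-methoxy-2-oxo-2H-pyran-6-yl)-1-(2,3,4,6-tetramethoxyphenyl)butane-1,3-dione
Product: 13 5-hydroxy-3,7-dimethoxy-2-(2,3,4,6-tetramethoxyphenyl)-4H-chromen-4-one, via ring-opened trioxo ester 11 (not isolated), via aryl 1,3-diketone 12 (not isolated)
Conditions: Mg(OMe)2 (6 equiv), MeOH, reflux, 12 h, argon; then conc. HCl to pH 1 in the same flask, 60 °C, 2 h
Reagents that add atoms: none
Why: Proposed new method: Mg(OMe)2 opens the 2-pyrone reversibly at the lactone carbonyl to the (E)-enol-ether trioxo ester 11, whose ketones are all held as magnesium enolates so that the ester is the only electrophilic carbonyl and the CH between C5 and C7 of the chain is the only carbanion that reaches it through a six-membered transition state, which gives ring A irreversibly by Claisen (Dieckmann-type) closure and aromatisation to the locally symmetric 2,6-dihydroxy-4-methoxyphenyl ketone 12, and acidifying the same flask lets either of the two equivalent phenols add to the aroyl carbonyl and lose water to close ring C (the last stage of a Baker–Venkataraman flavone synthesis), which erases the CH(OMe) centre and fixes 5-OH/7-OMe without a protecting group; the closest known reaction types are the biomimetic conversion of 6-(2-oxoalkyl)-2-pyrones into acylphloroglucinols by Mg(OMe)2 and the acid cyclodehydration of o-hydroxyaryl 1,3-diketones, which have not been run in tandem on such a pyrone-masked pentaketide.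

**Step 5**
Reactants: 13 5-hydroxy-3,7-dimethoxy-2-(2,3,4,6-tetramethoxyphenyl)-4H-chromen-4-one
Product: 14 2-(5-hydroxy-3,7-dimethoxy-4-oxo-4H-chromen-2-yl)-3,5-dimethoxycyclohexa-2,5-diene-1,4-dione (target)
Conditions: (NH4)2Ce(NO3)6 (2.3 equiv), MeCN/H2O 3:1, 0 °C, 15 min
Reagents that add atoms: water, O
Why: Oxidative demethylation of a hydroquinone dimethyl ether by tetravalent cerium: ring B is by far the most electron-rich arene and holds the only para-dimethoxy pair (C3'/C6'), so two one-electron oxidations with attack of water at these carbons release two MeOH and give the 2,6-dimethoxy-1,4-benzoquinone, while the hydrogen-bonded 5-OH on the acyl-deactivated ring A and the 3-OMe enol ether are left alone, and no stereocentre is formed.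

**Compound list**
1 | 4-methoxy-6-methyl-2H-pyran-2-one | CC1=CC(OC)=CC(=O)O1 | starting material
2 | methyl methoxyacetate | COCC(=O)OC | starting material
3 | (4-methoxy-2-oxo-2H-pyran-6-yl)methyllithium (extended dienolate, drawn C-lithiated) | [Li]CC1=CC(OC)=CC(=O)O1 | intermediate
4 | 4-methoxy-6-(3-methoxy-2-oxopropyl)-2H-pyran-2-one | COCC(=O)CC1=CC(OC)=CC(=O)O1 | intermediate
5 | 1,2,3,5-tetramethoxybenzene | COc1cc(OC)c(OC)c(OC)c1 | starting material
6 | 2,3,4,6-tetramethoxyphenyllithium | [Li]c1c(OC)cc(OC)c(OC)c1OC | intermediate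
7 | 2,3,4,6-tetramethoxybenzoic acid | OC(=O)c1c(OC)cc(OC)c(OC)c1OC | intermediate
8 | 2,3,4,6-tetramethoxybenzoyl chloride | ClC(=O)c1c(OC)cc(OC)c(OC)c1OC | intermediate
9 | dilithio dianion of 4 (bis-enolate, drawn C-lithiated at both carbons flanking the ketone) | [Li]C(OC)C(=O)C([Li])C1=CC(OC)=CC(=O)O1 | intermediate
10 | 2-methoxy-4-(4-methoxy-2-oxo-2H-pyran-6-yl)-1-(2,3,4,6-tetramethoxyphenyl)butane-1,3-dione (racemic, enolisable CH(OMe)) | COC1=CC(=O)OC(CC(=O)C(OC)C(=O)c2c(OC)cc(OC)c(OC)c2OC)=C1 | intermediate
11 | methyl (2E)-3,8-dimethoxy-5,7,9-trioxo-9-(2,3,4,6-tetramethoxyphenyl)non-2-enoate (as magnesium enolate, racemic at C8) | COC(=O)/C=C(/OC)CC(=O)CC(=O)C(OC)C(=O)c1c(OC)cc(OC)c(OC)c1OC | intermediate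
12 | 1-(2,6-dihydroxy-4-methoxyphenyl)-2-methoxy-3-(2,3,4,6-tetramethoxyphenyl)propane-1,3-dione (racemic, enolisable) | COc1cc(O)c(C(=O)C(OC)C(=O)c2c(OC)cc(OC)c(OC)c2OC)c(O)c1 | intermediate
13 | 5-hydroxy-3,7-dimethoxy-2-(2,3,4,6-tetramethoxyphenyl)-4H-chromen-4-one | COc1cc(O)c2c(=O)c(OC)c(-c3c(OC)cc(OC)c(OC)c3OC)oc2c1 | intermediate
14 | 2-(5-hydroxy-3,7-dimethoxy-4-oxo-4H-chromen-2-yl)-3,5-dimethoxycyclohexa-2,5-diene-1,4-dione (achiral) | COC1=CC(=O)C(c2oc3cc(OC)cc(O)c3c(=O)c2OC)=C(OC)C1=O | target

**Step count**
Total step count: 5. Longest linear sequence: 4 (steps 1, 3, 4, 5, or equally steps 2, 3, 4, 5).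

**Steps most likely to fail**

Step 4. The risks are aldol-type closure to a resorcylate instead of the Claisen mode, and retro-Claisen loss of the aroyl group in hot methoxide. The fallback sets out from 4 and 8 and comes back at 12. The Mg(OMe)2 isomerisation is run on the simple ketone 4, the case nearest to known pyrone-to-acylphloroglucinol chemistry. This gives 1-(2,6-dihydroxy-4-methoxyphenyl)-2-methoxyethan-1-one F1. Its lithium polyanion (LiN(SiMe3)2, 4.2 equiv, THF, −78 °C) is C-aroylated by acid chloride 8 to give diketone 12. This time 12 is isolated and closed to 13 with catalytic H2SO4 in AcOH at 60 °C. Ring A is thus made before the sensitive aroyl diketone exists.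

Step 3. The risks are the hindered aroyl chloride, proton transfer from the product, and O-acylation. The fallback sets out from 4 and 5 and comes back at 10. Aryllithium 6 (from 5) is quenched with DMF to give 2,3,4,6-tetramethoxybenzaldehyde F2. Dianion 9 is then needed in only one equivalent, because an alkoxide and not an acidic diketone is formed. It adds to F2 in an aldol reaction to give 6-[4-hydroxy-3-methoxy-2-oxo-4-(2,3,4,6-tetramethoxyphenyl)butyl]-4-methoxy-2H-pyran-2-one F3, a diastereomer mixture of no consequence. Dess–Martin periodinane in CH2Cl2 oxidises the benzylic carbinol of F3 to 10.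

Step 5. The risk is oxidation or nitration of the free phenol ring A by tetravalent cerium. The fallback sets out from 13 and comes back at 14. The 5-OH is acetylated (Ac2O, pyridine, DMAP cat.) to give 3,7-dimethoxy-4-oxo-2-(2,3,4,6-tetramethoxyphenyl)-4H-chromen-5-yl acetate F4, in which ring A is deactivated and carries no phenol. Treatment with (NH4)2Ce(NO3)6 in MeCN/H2O gives 2-(2,4-dimethoxy-3,6-dioxocyclohexa-1,4-dien-1-yl)-3,7-dimethoxy-4-oxo-4H-chromen-5-yl acetate F5. The labile peri-acetate is then removed by acid methanolysis (AcCl cat., MeOH, rt). Under these conditions exchange of the quinone OMe groups is degenerate, and 14 is obtained.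

**Further compounds**
F1 | step 4 | 1-(2,6-dihydroxy-4-methoxyphenyl)-2-methoxyethan-1-one | COCC(=O)c1c(O)cc(OC)cc1O
F2 | step 3 | 2,3,4,6-tetramethoxybenzaldehyde | O=Cc1c(OC)cc(OC)c(OC)c1OC
F3 | step 3 | 6-[4-hydroxy-3-methoxy-2-oxo-4-(2,3,4,6-tetramethoxyphenyl)butyl]-4-methoxy-2H-pyran-2-one (racemic diastereomer mixture) | COC1=CC(=O)OC(CC(=O)C(OC)C(O)c2c(OC)cc(OC)c(OC)c2OC)=C1
F4 | step 5 | 3,7-dimethoxy-4-oxo-2-(2,3,4,6-tetramethoxyphenyl)-4H-chromen-5-yl acetate | COc1cc(OC(C)=O)c2c(=O)c(OC)c(-c3c(OC)cc(OC)c(OC)c3OC)oc2c1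
F5 | step 5 | 2-(2,4-dimethoxy-3,6-dioxocyclohexa-1,4-dien-1-yl)-3,7-dimethoxy-4-oxo-4H-chromen-5-yl acetate | COC1=CC(=O)C(c2oc3cc(OC)cc(OC(C)=O)c3c(=O)c2OC)=C(OC)C1=O
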